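**Retrosynthetic overview**
1. Locants are those of the isochromene core: O2, C3 (side chain), C4, C4a, C5 (Cl), C6 (C=O), C7 (Me, OH), C8 (OAc), C8a (H), C1 (OCH2).
2. Enabling feature: in the carbocycle (C4a, C5, C6, C7, C8, C8a) the oxygen on C6 and the carbon C1 on C8a are 1,4-related across the C4a=C5 double bond, and C8 carries oxygen. This is the retron of a [4+2] adduct of a 2-pyrone (diene C6=C5–C4a=C8a, lactone bridge O–C1(=O) from C6 to C8a) with an enol ether (C7=C8).
3. Disconnections, backwards: C8 O-acetyl; C5–Cl (electrophilic chlorination); O2–C3 (6-endo hydroalkoxylation of a C4a-alkynyl enone by the C1 hydroxyl); C7–OH (enolate oxidation on a trans-locked ring); C4a–C4 (Sonogashira at a C4a enol triflate); then C6–C7 and C8–C8a together by inverse-electron-demand Diels–Alder reaction of 2-oxo-2H-pyran-4-yl triflate with a chiral (Z)-prop-1-enyl ether.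
4. Ring order: the carbocycle first, inside a 2-oxabicyclo[2.2.2]octenone whose lactone bridge is then opened by reduction; a temporary 1,3-dioxane on O8 and the C1 oxygen; the pyran ring last.
5. Stereocontrol: C8 and C8a from the cycloaddition (endo, auxiliary on the enol ether oxygen), C7 from C8 in the locked ring, the side-chain centre from an Evans methylation; the side chain enters as a terminal dienyne.

Key step: step 4

Remark: 4-hydroxy-2H-pyran-2-one, (S)-1-(2,4,6-triisopropylphenyl)ethanol and diethyl [3-(trimethylsilyl)prop-2-yn-1-yl]phosphonate are taken as catalogue compounds.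

**Route**

Step 1
Reactants: 1 (S)-1-(2,4,6-triisopropylphenyl)ethanol
Product: 2 allyl (S)-1-(2,4,6-triisopropylphenyl)ethyl ether
Conditions: KH, allyl bromide, THF, 0 °C to rt
Reagents that add atoms: allyl bromide, C=CCBr
Why: Williamson etherification of the potassium alkoxide with the allylic halide (SN2) should proceed without touching the benzylic stereocentre.

Step 2
Reactants: 2 allyl (S)-1-(2,4,6-triisopropylphenyl)ethyl ether
Product: 3 (Z)-prop-1-enyl (S)-1-(2,4,6-triisopropylphenyl)ethyl ether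
Conditions: KOtBu (0.5 equiv), DMSO, rt to 60 °C
Reagents that add atoms: none
Why: Base-mediated isomerisation of the allyl ether to the prop-1-enyl ether passes through the cis-configured, potassium-chelated oxyallyl anion and should therefore give the Z enol ether under kinetic control.

Step 3
Reactants: 4 4-hydroxy-2H-pyran-2-one
Product: 5 2-oxo-2H-pyran-4-yl trifluoromethanesulfonate
Conditions: (CF3SO2)2O, Et3N, CH2Cl2, −78 to 0 °C
Reagents that add atoms: trifluoromethanesulfonic anhydride, O=S(=O)(OS(=O)(=O)C(F)(F)F)C(F)(F)F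
Why: O-sulfonylation of the acidic vinylogous carboxylic acid gives the enol triflate, which lowers the LUMO of the pyrone for the cycloaddition and later serves as the handle for the C4a–C4 bond.

Step 4
Reactants: 5 2-oxo-2H-pyran-4-yl trifluoromethanesulfonate; 3 (Z)-prop-1-enyl (S)-1-(2,4,6-triisopropylphenyl)ethyl ether
Product: 6 (1S,4R,7R,8S)-7-methyl-3-oxo-8-[(S)-1-(2,4,6-triisopropylphenyl)ethoxy]-2-oxabicyclo[2.2.2]oct-5-en-5-yl trifluoromethanesulfonate (methyl and alkoxy groups both syn to the C5=C6 bridge)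
Conditions: 3 (1.5 equiv), CH2Cl2, 12 kbar, 25 °C
Reagents that add atoms: none
Why: Concerted but asynchronous inverse-electron-demand Diels–Alder reaction: the HOMO of the enol ether, with its largest coefficient on the methyl-bearing carbon β to oxygen (future C7), attacks the LUMO of the triflate-activated 2-pyrone at its C6 (the δ-carbon of the unsaturated lactone, future C6), and the alkoxy-bearing carbon (future C8) closes onto pyrone C3 (future C8a). The closest known reaction type is the cycloaddition of 3- and 5-halo-2-pyrones with alkyl vinyl ethers under high pressure or mild heating, which gives isolable 2-oxabicyclo[2.2.2]oct-5-en-3-ones with this regiochemistry and endo selectivity. The step closes the six-membered carbocycle by an intermolecular [4+2] cycloaddition that is suprafacial on both partners, the pyranone ring surviving as the lactone bridge that ties the C6 oxygen to C1 on C8a. C8 and C8a are set relative to each other by the endo transition state (alkoxy group under the C4a=C5 unit, therefore anti to the lactone bridge, so that O8 is trans to C1), the Z geometry of the enol ether is transferred as cis methyl and alkoxy groups, and the absolute sense is set by the auxiliary: in the s-trans enol ether with the carbinol C–H in the plane, the triisopropylphenyl group of the (S)-auxiliary shields one face and the pyrone should add to the other, which gives the C8 and C8a configuration of the target. The step needs regio-, endo- and π-facial selectivity and retention of CO2; these are secured by the single strong donor on the dienophile (oxygen on C8 only), by the compact endo transition state favoured under pressure, by the bulky auxiliary, and by running the reaction at 25 °C.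

Step 5
Reactants: 6 (1S,4R,7R,8S)-7-methyl-3-oxo-8-[(S)-1-(2,4,6-triisopropylphenyl)ethoxy]-2-oxabicyclo[2.2.2]oct-5-en-5-yl trifluoromethanesulfonate
Product: 7 (1S,4R,7R,8S)-8-hydroxy-7-methyl-3-oxo-2-oxabicyclo[2.2.2]oct-5-en-5-yl trifluoromethanesulfonate
Conditions: CF3CO2H, CH2Cl2, 0 °C
Reagents that add atoms: none
Why: Acidolysis of the 1-arylethyl ether through the benzylic cation (E1 loss of the auxiliary as the styrene) should free the C8 hydroxyl while the lactone and the enol triflate, both stable to anhydrous acid, remain.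

Step 6
Reactants: 7 (1S,4R,7R,8S)-8-hydroxy-7-methyl-3-oxo-2-oxabicyclo[2.2.2]oct-5-en-5-yl trifluoromethanesulfonate
Product: 8 3,5-dihydroxy-6-(hydroxymethyl)-4-methylcyclohex-1-en-1-yl trifluoromethanesulfonate (3-OH cis to CH2OH; 5-OH trans to CH2OH and cis to 4-CH3; C5 and C6 of this name are C8 and C8a of the target and have its configuration)
Conditions: LiBH4, THF, 0 °C to rt
Reagents that add atoms: none
Why: Borohydride reduction of the bridged lactone should open the bicycle to the C1 primary alcohol and the C6 allylic alcohol, the enol triflate being inert to this mild hydride donor.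

Step 7
Reactants: 8 3,5-dihydroxy-6-(hydroxymethyl)-4-methylcyclohex-1-en-1-yl trifluoromethanesulfonate
Product: 9 7-hydroxy-2,2,8-trimethyl-4a,7,8,8a-tetrahydro-4H-benzo[d][1,3]dioxin-5-yl trifluoromethanesulfonate (trans-fused acetonide on O8 and the C1 oxygen)
Conditions: 2,2-dimethoxypropane, PPTS (cat.), CH2Cl2, rt
Reagents that add atoms: 2,2-dimethoxypropane, COC(C)(C)OC
Why: Acid-catalysed transketalisation should engage only the pair O8 and C1–OH, which can close a trans-fused chair 1,3-dioxane, because the C6 hydroxyl is trans-1,3 to O8 and cannot bridge; the acetonide protects the diol and locks the ring conformation.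

Step 8
Reactants: 9 7-hydroxy-2,2,8-trimethyl-4a,7,8,8a-tetrahydro-4H-benzo[d][1,3]dioxin-5-yl trifluoromethanesulfonate
Product: 10 2,2,8-trimethyl-7-oxo-4a,7,8,8a-tetrahydro-4H-benzo[d][1,3]dioxin-5-yl trifluoromethanesulfonate
Conditions: Dess–Martin periodinane, CH2Cl2, rt
Reagents that add atoms: none
Why: Dess–Martin oxidation of the only free hydroxyl (allylic, C6) should give the β-triflyloxy enone, a stable and standard class of coupling partner.

Step 9
Reactants: 11 (R)-4-benzyloxazolidin-2-one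
Product: 12 (R)-4-benzyl-3-butanoyloxazolidin-2-one
Conditions: n-BuLi, THF, −78 °C; butanoyl chloride, −78 to 0 °C
Reagents that add atoms: butanoyl chloride, CCCC(Cl)=O
Why: N-acylation of the lithiated oxazolidinone by the acid chloride is the standard entry to the Evans imide.

Step 10
Reactants: 12 (R)-4-benzyl-3-butanoyloxazolidin-2-one
Product: 13 (R)-4-benzyl-3-[(R)-2-methylbutanoyl]oxazolidin-2-one
Conditions: NaN(SiMe3)2, THF, −78 °C; CH3I
Reagents that add atoms: iodomethane, CI
Why: Evans alkylation, in which the chelated Z sodium enolate is methylated on the face opposite the benzyl group, which for the butanoyl imide of the (R)-auxiliary sets the (R) α-centre.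

Step 11
Reactants: 13 (R)-4-benzyl-3-[(R)-2-methylbutanoyl]oxazolidin-2-one
Product: 14 (R)-2-methylbutan-1-ol
Conditions: LiBH4, H2O (1 equiv), Et2O, 0 °C
Reagents that add atoms: none
Why: Hydride cleavage of the imide at the exocyclic carbonyl should give the primary alcohol without epimerisation and return the auxiliary.

Step 12
Reactants: 14 (R)-2-methylbutan-1-ol; 15 2-(triphenylphosphoranylidene)propanal
Product: 17 (2E,4R)-2,4-dimethylhex-2-enal, via (R)-2-methylbutanal 16 (not isolated)
Conditions: (COCl)2, DMSO, Et3N, CH2Cl2, −78 °C; then 15, 40 °C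
Reagents that add atoms: none
Why: Swern oxidation followed in the same flask by Wittig olefination with the formyl-stabilised ylide avoids isolation of the volatile and configurationally labile aldehyde and should give the E trisubstituted enal.

Step 13
Reactants: 17 (2E,4R)-2,4-dimethylhex-2-enal; 18 diethyl [3-(trimethylsilyl)prop-2-yn-1-yl]phosphonate
Product: 19 [(3E,5E,7R)-5,7-dimethylnona-3,5-dien-1-yn-1-yl]trimethylsilane
Conditions: LiN(SiMe3)2, THF, −78 to 0 °C
Reagents that add atoms: none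
Why: Horner–Wadsworth–Emmons olefination with the lithiated propargylic phosphonate should give the E enyne by reversible addition and elimination through the anti oxaphosphetane.

Step 14
Reactants: 19 [(3E,5E,7R)-5,7-dimethylnona-3,5-dien-1-yn-1-yl]trimethylsilane
Product: 20 (3E,5E,7R)-5,7-dimethylnona-3,5-dien-1-yne
Conditions: K2CO3 (cat.), CH3OH, rt
Reagents that add atoms: none
Why: Methanolysis of the alkynyl C–Si bond by catalytic methoxide frees the terminal alkyne.

Step 15
Reactants: 10 2,2,8-trimethyl-7-oxo-4a,7,8,8a-tetrahydro-4H-benzo[d][1,3]dioxin-5-yl trifluoromethanesulfonate; 20 (3E,5E,7R)-5,7-dimethylnona-3,5-dien-1-yne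
Product: 21 5-[(3E,5E,7R)-5,7-dimethylnona-3,5-dien-1-yn-1-yl]-2,2,8-trimethyl-4a,8a-dihydro-4H-benzo[d][1,3]dioxin-7(8H)-one (trans-fused)
Conditions: Pd(PPh3)4 (5 mol %), CuI (10 mol %), Et3N, THF, rt
Reagents that add atoms: none
Why: Sonogashira coupling, in which zerovalent palladium inserts readily into the activated C4a–O bond of the β-triflyloxy enone and the copper acetylide of 20 is transferred, forming the C4a–C4 bond.

Step 16
Reactants: 21 5-[(3E,5E,7R)-5,7-dimethylnona-3,5-dien-1-yn-1-yl]-2,2,8-trimethyl-4a,8a-dihydro-4H-benzo[d][1,3]dioxin-7(8H)-one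
Product: 22 5-[(3E,5E,7R)-5,7-dimethylnona-3,5-dien-1-yn-1-yl]-8-hydroxy-2,2,8-trimethyl-4a,8a-dihydro-4H-benzo[d][1,3]dioxin-7(8H)-one (8-OH cis to the ring oxygen on C8a of this name, that is C7–OH cis to O8 of the target)
Conditions: NaN(SiMe3)2, THF, −78 °C; then 2-(phenylsulfonyl)-3-phenyloxaziridine, −78 °C
Reagents that add atoms: 2-(phenylsulfonyl)-3-phenyloxaziridine, O=S(=O)(c1ccccc1)N1OC1c1ccccc1
Why: Kinetic α′-deprotonation gives the cross-conjugated C6–C7 enolate, which is oxidised by the N-sulfonyloxaziridine (Davis oxidation); in the trans-fused, conformationally locked bicycle the oxidant should attack axially, anti to the axial C8–H (torsional control) and away from the axial acetonide methyl, placing the new C7–OH cis to O8 and the methyl group equatorial.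

Step 17
Reactants: 22 5-[(3E,5E,7R)-5,7-dimethylnona-3,5-dien-1-yn-1-yl]-8-hydroxy-2,2,8-trimethyl-4a,8a-dihydro-4H-benzo[d][1,3]dioxin-7(8H)-one
Product: 24 (7R,8R,8aR)-3-[(1E,3E,5R)-3,5-dimethylhepta-1,3-dien-1-yl]-7,8-dihydroxy-7-methyl-1,7,8,8a-tetrahydro-6H-isochromen-6-one, via trihydroxy ynenone 23 (not isolated)
Conditions: AcOH/H2O/THF (3:1:1), rt; then AuCl(PPh3)/AgOSO2CF3 (5 mol %), CH2Cl2, rt
Reagents that add atoms: none
Why: Mild aqueous acid removes the 1,3-dioxane, and the cationic monovalent gold catalyst then activates the alkyne for 6-endo-dig attack of the C1 hydroxyl at C3, the δ-carbon of the ynenone, followed by protodeauration at C4; closure through O8 would give a bridged ring with a bridgehead alkene and is excluded.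

Step 18
Reactants: 24 (7R,8R,8aR)-3-[(1E,3E,5R)-3,5-dimethylhepta-1,3-dien-1-yl]-7,8-dihydroxy-7-methyl-1,7,8,8a-tetrahydro-6H-isochromen-6-one
Product: 25 (7R,8R,8aR)-5-chloro-3-[(1E,3E,5R)-3,5-dimethylhepta-1,3-dien-1-yl]-7,8-dihydroxy-7-methyl-1,7,8,8a-tetrahydro-6H-isochromen-6-one
Conditions: N-chlorosuccinimide (1.05 equiv), CH2Cl2, 0 °C
Reagents that add atoms: N-chlorosuccinimide, O=C1CCC(=O)N1Cl
Why: Electrophilic chlorination at C5, the α-carbon of the push–pull system O2–C3=C4–C4a=C5–C6=O where the HOMO coefficient is largest, followed by loss of H5 restores the vinylogous ester, as in the C2 halogenation of 3-alkoxyenones.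

Step 19
Reactants: 25 (7R,8R,8aR)-5-chloro-3-[(1E,3E,5R)-3,5-dimethylhepta-1,3-dien-1-yl]-7,8-dihydroxy-7-methyl-1,7,8,8a-tetrahydro-6H-isochromen-6-one
Product: 26 (7R,8R,8aR)-5-chloro-3-[(1E,3E,5R)-3,5-dimethylhepta-1,3-dien-1-yl]-7-hydroxy-7-methyl-6-oxo-6,7,8,8a-tetrahydro-1H-isochromen-8-yl acetate
Conditions: Ac2O, pyridine, DMAP (cat.), CH2Cl2, 0 °C
Reagents that add atoms: acetic anhydride, CC(=O)OC(C)=O
Why: DMAP-catalysed acylation should be selective for the secondary C8 hydroxyl, the tertiary α-ketol hydroxyl at C7 being too hindered under these conditions.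

**Compound list**
1 | (S)-1-(2,4,6-triisopropylphenyl)ethanol | C[C@H](O)c1c(C(C)C)cc(C(C)C)cc1C(C)C | starting material
2 | allyl (S)-1-(2,4,6-triisopropylphenyl)ethyl ether | C[C@H](OCC=C)c1c(C(C)C)cc(C(C)C)cc1C(C)C | intermediate
3 | (Z)-prop-1-enyl (S)-1-(2,4,6-triisopropylphenyl)ethyl ether | C[C@H](O/C=C\C)c1c(C(C)C)cc(C(C)C)cc1C(C)C | intermediate
4 | 4-hydroxy-2H-pyran-2-one | O=C1C=C(O)C=CO1 | starting material
5 | 2-oxo-2H-pyran-4-yl trifluoromethanesulfonate | O=C1C=C(OS(=O)(=O)C(F)(F)F)C=CO1 | intermediate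
6 | (1S,4R,7R,8S)-7-methyl-3-oxo-8-[(S)-1-(2,4,6-triisopropylphenyl)ethoxy]-2-oxabicyclo[2.2.2]oct-5-en-5-yl trifluoromethanesulfonate | O=C1O[C@@H]2C=C(OS(=O)(=O)C(F)(F)F)[C@H]1[C@@H](O[C@@H](C)c3c(C(C)C)cc(C(C)C)cc3C(C)C)[C@H]2C | intermediate
7 | (1S,4R,7R,8S)-8-hydroxy-7-methyl-3-oxo-2-oxabicyclo[2.2.2]oct-5-en-5-yl trifluoromethanesulfonate | O=C1O[C@@H]2C=C(OS(=O)(=O)C(F)(F)F)[C@H]1[C@@H](O)[C@H]2C | intermediate
8 | 3,5-dihydroxy-6-(hydroxymethyl)-4-methylcyclohex-1-en-1-yl trifluoromethanesulfonate (3-OH cis to CH2OH, 5-OH trans to CH2OH) | O[C@@H]1C=C(OS(=O)(=O)C(F)(F)F)[C@H](CO)[C@@H](O)[C@H]1C | intermediate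
9 | 7-hydroxy-2,2,8-trimethyl-4a,7,8,8a-tetrahydro-4H-benzo[d][1,3]dioxin-5-yl trifluoromethanesulfonate (trans-fused) | O[C@@H]1C=C(OS(=O)(=O)C(F)(F)F)[C@@H]2COC(C)(C)O[C@H]2[C@H]1C | intermediate
10 | 2,2,8-trimethyl-7-oxo-4a,7,8,8a-tetrahydro-4H-benzo[d][1,3]dioxin-5-yl trifluoromethanesulfonate (trans-fused) | O=C1C=C(OS(=O)(=O)C(F)(F)F)[C@@H]2COC(C)(C)O[C@H]2[C@H]1C | intermediate
11 | (R)-4-benzyloxazolidin-2-one | O=C1N[C@H](Cc2ccccc2)CO1 | starting material
12 | (R)-4-benzyl-3-butanoyloxazolidin-2-one | CCCC(=O)N1[C@H](Cc2ccccc2)COC1=O | intermediate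
13 | (R)-4-benzyl-3-[(R)-2-methylbutanoyl]oxazolidin-2-one | CC[C@@H](C)C(=O)N1[C@H](Cc2ccccc2)COC1=O | intermediate
14 | (R)-2-methylbutan-1-ol | CC[C@@H](C)CO | intermediate
15 | 2-(triphenylphosphoranylidene)propanal | CC(C=O)=P(c1ccccc1)(c1ccccc1)c1ccccc1 | starting material
16 | (R)-2-methylbutanal | CC[C@@H](C)C=O | intermediate
17 | (2E,4R)-2,4-dimethylhex-2-enal | CC[C@@H](C)/C=C(C)/C=O | intermediate
18 | diethyl [3-(trimethylsilyl)prop-2-yn-1-yl]phosphonate | CCOP(=O)(CC#C[Si](C)(C)C)OCC | starting material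
19 | [(3E,5E,7R)-5,7-dimethylnona-3,5-dien-1-yn-1-yl]trimethylsilane | CC[C@@H](C)/C=C(C)/C=C/C#C[Si](C)(C)C | intermediate
20 | (3E,5E,7R)-5,7-dimethylnona-3,5-dien-1-yne | CC[C@@H](C)/C=C(C)/C=C/C#C | intermediate
21 | 5-[(3E,5E,7R)-5,7-dimethylnona-3,5-dien-1-yn-1-yl]-2,2,8-trimethyl-4a,8a-dihydro-4H-benzo[d][1,3]dioxin-7(8H)-one (trans-fused) | O=C1C=C(C#C/C=C/C(C)=C/[C@H](C)CC)[C@@H]2COC(C)(C)O[C@H]2[C@H]1C | intermediate
22 | 5-[(3E,5E,7R)-5,7-dimethylnona-3,5-dien-1-yn-1-yl]-8-hydroxy-2,2,8-trimethyl-4a,8a-dihydro-4H-benzo[d][1,3]dioxin-7(8H)-one (trans-fused, 8-OH cis to the adjacent ring oxygen) | O=C1C=C(C#C/C=C/C(C)=C/[C@H](C)CC)[C@@H]2COC(C)(C)O[C@H]2[C@@]1(C)O | intermediate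
23 | 3-[(3E,5E,7R)-5,7-dimethylnona-3,5-dien-1-yn-1-yl]-5,6-dihydroxy-4-(hydroxymethyl)-6-methylcyclohex-2-en-1-one (5-OH and 6-OH cis, CH2OH trans to 5-OH) | O=C1C=C(C#C/C=C/C(C)=C/[C@H](C)CC)[C@H](CO)[C@@H](O)[C@@]1(C)O | intermediate
24 | (7R,8R,8aR)-3-[(1E,3E,5R)-3,5-dimethylhepta-1,3-dien-1-yl]-7,8-dihydroxy-7-methyl-1,7,8,8a-tetrahydro-6H-isochromen-6-one | CC[C@@H](C)/C=C(C)/C=C/C1=CC2=CC(=O)[C@](C)(O)[C@H](O)[C@H]2CO1 | intermediate
25 | (7R,8R,8aR)-5-chloro-3-[(1E,3E,5R)-3,5-dimethylhepta-1,3-dien-1-yl]-7,8-dihydroxy-7-methyl-1,7,8,8a-tetrahydro-6H-isochromen-6-one | CC[C@@H](C)/C=C(C)/C=C/C1=CC2=C(Cl)C(=O)[C@](C)(O)[C@H](O)[C@H]2CO1 | intermediate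
26 | (7R,8R,8aR)-5-chloro-3-[(1E,3E,5R)-3,5-dimethylhepta-1,3-dien-1-yl]-7-hydroxy-7-methyl-6-oxo-6,7,8,8a-tetrahydro-1H-isochromen-8-yl acetate | CC[C@@H](C)/C=C(C)/C=C/C1=CC2=C(Cl)C(=O)[C@](C)(O)[C@H](OC(C)=O)[C@H]2CO1 | target

**Totals**
Total step count: 19.
Longest linear sequence: 12 steps (steps 1, 2, 4, 5, 6, 7, 8, 15, 16, 17, 18, 19).

**Steps most likely to fail, with fallbacks**

Step 4. The cycloaddition of the only moderately activated pyranone with a hindered 1,2-disubstituted enol ether may be too slow even at 12 kbar. Forcing it thermally would bring loss of CO2 from the adduct and erosion of the facial bias. The fallback adds a temporary activating bromine. It sets out from 4, which is brominated at C3 (N-bromosuccinimide, CH3CN, rt) to 3-bromo-4-hydroxy-2H-pyran-2-one F1 and triflated as in step 3 to 3-bromo-2-oxo-2H-pyran-4-yl trifluoromethanesulfonate F2. 3-Bromo-2-pyrones add enol ethers at ambient pressure and moderate temperature with the same regio- and endo-selectivity, so F2 and 3 (toluene, 60 °C) should give the bridgehead bromide (1S,4S,7S,8S)-4-bromo-7-methyl-3-oxo-8-[(S)-1-(2,4,6-triisopropylphenyl)ethoxy]-2-oxabicyclo[2.2.2]oct-5-en-5-yl trifluoromethanesulfonate F3. Radical debromination (Bu3SnH, AIBN, benzene, 80 °C), which at a bridgehead can only occur with retention, comes back to the route at 6.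

Step 16. The base may deprotonate at the γ-position (C8a) or add to the ynenone, and the hindered tertiary enolate may be oxidised incompletely. The fallback moves the oxidation before the alkyne is attached and changes it to a Rubottom oxidation. It sets out from 10, which is converted (LiN(SiMe3)2, Me3SiCl, THF, −78 °C) into 2,2,8-trimethyl-7-(trimethylsilyloxy)-4a,8a-dihydro-4H-benzo[d][1,3]dioxin-5-yl trifluoromethanesulfonate F4. Its only electron-rich alkene (C6=C7) is epoxidised with dimethyldioxirane (acetone, −78 °C), again anti to the axial C8–H, and mild acid (citric acid, CH3OH) should give 8-hydroxy-2,2,8-trimethyl-7-oxo-4a,7,8,8a-tetrahydro-4H-benzo[d][1,3]dioxin-5-yl trifluoromethanesulfonate F5. Sonogashira coupling of F5 with 20 under the conditions of step 15 comes back to the route at 22.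

Step 6. Hydride may attack sulfur of the enol triflate (S–O cleavage to the C4a ketone and over-reduction) in competition with reduction of the lactone. The fallback changes the order so that no triflate meets a hydride. It sets out from 7, which is coupled with 20 (conditions of step 15) to 5-[(3E,5E,7R)-5,7-dimethylnona-3,5-dien-1-yn-1-yl]-8-hydroxy-7-methyl-2-oxabicyclo[2.2.2]oct-5-en-3-one F6. LiBH4 then gives 5-[(3E,5E,7R)-5,7-dimethylnona-3,5-dien-1-yn-1-yl]-4-(hydroxymethyl)-2-methylcyclohex-5-ene-1,3-diol F7, and 2,2-dimethoxypropane/PPTS gives 5-[(3E,5E,7R)-5,7-dimethylnona-3,5-dien-1-yn-1-yl]-2,2,8-trimethyl-4a,7,8,8a-tetrahydro-4H-benzo[d][1,3]dioxin-7-ol F8. Dess–Martin oxidation of F8 comes back to the route at 21.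

**Further compounds**
F1 | step 4 | 3-bromo-4-hydroxy-2H-pyran-2-one | O=C1OC=CC(O)=C1Br
F2 | step 4 | 3-bromo-2-oxo-2H-pyran-4-yl trifluoromethanesulfonate | O=C1OC=CC(OS(=O)(=O)C(F)(F)F)=C1Br
F3 | step 4 | (1S,4S,7S,8S)-4-bromo-7-methyl-3-oxo-8-[(S)-1-(2,4,6-triisopropylphenyl)ethoxy]-2-oxabicyclo[2.2.2]oct-5-en-5-yl trifluoromethanesulfonate | O=C1O[C@@H]2C=C(OS(=O)(=O)C(F)(F)F)[C@@]1(Br)[C@@H](O[C@@H](C)c3c(C(C)C)cc(C(C)C)cc3C(C)C)[C@H]2C
F4 | step 16 | 2,2,8-trimethyl-7-(trimethylsilyloxy)-4a,8a-dihydro-4H-benzo[d][1,3]dioxin-5-yl trifluoromethanesulfonate | CC1=C(O[Si](C)(C)C)C=C(OS(=O)(=O)C(F)(F)F)[C@@H]2COC(C)(C)O[C@@H]12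
F5 | step 16 | 8-hydroxy-2,2,8-trimethyl-7-oxo-4a,7,8,8a-tetrahydro-4H-benzo[d][1,3]dioxin-5-yl trifluoromethanesulfonate | O=C1C=C(OS(=O)(=O)C(F)(F)F)[C@@H]2COC(C)(C)O[C@H]2[C@@]1(C)O
F6 | step 6 | 5-[(3E,5E,7R)-5,7-dimethylnona-3,5-dien-1-yn-1-yl]-8-hydroxy-7-methyl-2-oxabicyclo[2.2.2]oct-5-en-3-one | O=C1O[C@@H]2C=C(C#C/C=C/C(C)=C/[C@H](C)CC)[C@H]1[C@@H](O)[C@H]2C
F7 | step 6 | 5-[(3E,5E,7R)-5,7-dimethylnona-3,5-dien-1-yn-1-yl]-4-(hydroxymethyl)-2-methylcyclohex-5-ene-1,3-diol | O[C@@H]1C=C(C#C/C=C/C(C)=C/[C@H](C)CC)[C@H](CO)[C@@H](O)[C@H]1C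
F8 | step 6 | 5-[(3E,5E,7R)-5,7-dimethylnona-3,5-dien-1-yn-1-yl]-2,2,8-trimethyl-4a,7,8,8a-tetrahydro-4H-benzo[d][1,3]dioxin-7-ol | O[C@@H]1C=C(C#C/C=C/C(C)=C/[C@H](C)CC)[C@@H]2COC(C)(C)O[C@H]2[C@H]1C
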